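**Retrosynthetic overview**

1. After removal of two N-Boc groups, the bond between the quaternary ring carbon C6 and the vinylic carbon C7 of the (E)-CH=CH–indole arm is cut. A tertiary C6 radical, released by decarboxylation of a redox-active ester of the C6 carboxylic acid, is joined to an N-Boc 5-vinylindole in a Heck-type alkenylation that also sets the quaternary centre and the E-alkene.
2. Enabling feature (ring numbered C1 = CH bearing the indol-5-yl, C2=C3(CH3), C4H2, C5H2, C6 = C(CH3)): C6 is an all-carbon sp3 centre next to the C1 methine with its large indolyl group, and it carries a styrene-type E-alkene. A planar C6 radical can therefore be attacked anti to the C1 indolyl and terminated by β-H loss, with CO2H at C6 as a traceless handle.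
3. The C6 acid comes from the aldehyde of a catalytic asymmetric Diels–Alder reaction of an (E)-1-(indol-5-yl)-3-methylbutadiene with methacrolein. This builds the cyclohexene (C1–C6 and C4–C5 bonds), places C2=C3(CH3) and sets C1; the C6 configuration is erased later, so only C1 must be controlled.
4. Diene and vinylindole both come from one N-Boc 5-bromo-3-(1,1-dimethylallyl)indole (Heck reaction with isoprene; Suzuki vinylation), made by Fischer indolisation of 4-bromophenylhydrazine with 3,3-dimethylpent-4-enal.
5. Ring order: indole ring (Fischer, used for both halves), then cyclohexene (Diels–Alder); no ring is closed in the fragment union.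

Key step: step 9

Remark: the ring numbering of the overview (C1–C6, C7 = vinylic CH on C6) is used in the Why lines; compound names carry IUPAC locants.

**Route**

Step 1
Reactants: 1 methyl 3,3-dimethylpent-4-enoate
Product: 2 3,3-dimethylpent-4-enal
Conditions: DIBAL-H (1.05 equiv), CH2Cl2, −78 °C; aq. Rochelle salt
Reagents that add atoms: none
Why: Partial ester reduction with DIBAL-H at −78 °C stops at the aluminium hemiacetal, which gives the aldehyde on work-up, and the quaternary carbon next to the vinyl group rules out isomerisation.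

Step 2
Reactants: 2 3,3-dimethylpent-4-enal; 3 4-bromophenylhydrazine hydrochloride
Product: 5 5-bromo-3-(2-methylbut-3-en-2-yl)-1H-indole, via arylhydrazone 4 (not isolated)
Conditions: AcOH, 25 → 90 °C
Reagents that add atoms: none
Why: Fischer indole synthesis, in which the hydrazone tautomerises at its only enolisable CH2, the [3,3]-shift and loss of ammonia make the aldehyde carbon C2 and the 1,1-dimethylallyl-bearing carbon C3, and the para bromine ends at C5.

Step 3
Reactants: 5 5-bromo-3-(2-methylbut-3-en-2-yl)-1H-indole
Product: 6 tert-butyl 5-bromo-3-(2-methylbut-3-en-2-yl)-1H-indole-1-carboxylate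
Conditions: Boc2O (1.2 equiv), DMAP (10 mol %), MeCN, 25 °C
Reagents that add atoms: di-tert-butyl dicarbonate, CC(C)(C)OC(=O)OC(=O)OC(C)(C)C
Why: DMAP-catalysed N-acylation of the indole gives a carbamate that tames the indole for the Lewis-acid and radical steps and is removable with base at the end.

Step 4
Reactants: 6 tert-butyl 5-bromo-3-(2-methylbut-3-en-2-yl)-1H-indole-1-carboxylate; 7 isoprene
Product: 8 tert-butyl 5-[(1E)-3-methylbuta-1,3-dien-1-yl]-3-(2-methylbut-3-en-2-yl)-1H-indole-1-carboxylate
Conditions: Pd(OAc)2 (5 mol %), P(o-tol)3 (10 mol %), Et3N (2 equiv), isoprene (8 equiv), MeCN, sealed tube, 100 °C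
Reagents that add atoms: none
Why: Mizoroki–Heck reaction with a conjugated diene, in which the arylpalladium adds to the unsubstituted vinyl terminus of isoprene and β-hydride elimination of the benzylic hydrogen gives the (E)-1-aryl-3-methylbuta-1,3-diene, the hindered 1,1-dimethylallyl vinyl group being outcompeted by the excess diene.

Step 5
Reactants: 6 tert-butyl 5-bromo-3-(2-methylbut-3-en-2-yl)-1H-indole-1-carboxylate; 9 4,4,5,5-tetramethyl-2-vinyl-1,3,2-dioxaborolane
Product: 10 tert-butyl 5-ethenyl-3-(2-methylbut-3-en-2-yl)-1H-indole-1-carboxylate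
Conditions: Pd(dppf)Cl2·CH2Cl2 (3 mol %), K3PO4, 1,4-dioxane/H2O 5:1, 70 °C
Reagents that add atoms: none
Why: Suzuki–Miyaura vinylation of the aryl bromide under mild phosphate conditions that the N-Boc group should tolerate.

Step 6
Reactants: 8 tert-butyl 5-[(1E)-3-methylbuta-1,3-dien-1-yl]-3-(2-methylbut-3-en-2-yl)-1H-indole-1-carboxylate; 11 methacrolein
Product: 12 tert-butyl 5-[(1S,6S)-6-formyl-3,6-dimethylcyclohex-2-en-1-yl]-3-(2-methylbut-3-en-2-yl)-1H-indole-1-carboxylate
Conditions: (S)-B-(o-tolyl)-diphenylprolinol oxazaborolidine (20 mol %), Tf2NH (17 mol %), methacrolein (3 equiv), CH2Cl2, −78 → −40 °C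
Reagents that add atoms: none
Why: Chiral oxazaborolidinium-catalysed Diels–Alder reaction, in which the 1-aryl and 3-methyl groups of the diene both direct C1 onto the α-carbon of the enal, and the diene should add formyl-endo to the face of the boron-bound s-trans enal remote from the catalyst phenyl group, which sets C1 in the sense of the target and C6 with formyl cis to the indolyl; the minor exo adduct, which carries the opposite C1 configuration, is removed by chromatography.

Step 7
Reactants: 12 tert-butyl 5-[(1S,6S)-6-formyl-3,6-dimethylcyclohex-2-en-1-yl]-3-(2-methylbut-3-en-2-yl)-1H-indole-1-carboxylate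
Product: 13 (1S,2S)-2-[1-(tert-butoxycarbonyl)-3-(2-methylbut-3-en-2-yl)-1H-indol-5-yl]-1,4-dimethylcyclohex-3-ene-1-carboxylic acid
Conditions: NaClO2, NaH2PO4, 2-methylbut-2-ene (20 equiv), t-BuOH/H2O, 0 → 25 °C
Reagents that add atoms: sodium chlorite, [Na+].[O-]Cl=O
Why: Pinnick oxidation converts the non-enolisable aldehyde into the acid without touching either stereocentre, and the alkene scavenger removes hypochlorous acid before it can attack the ring alkene, the vinyl groups or the indole.

Step 8
Reactants: 13 (1S,2S)-2-[1-(tert-butoxycarbonyl)-3-(2-methylbut-3-en-2-yl)-1H-indol-5-yl]-1,4-dimethylcyclohex-3-ene-1-carboxylic acid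
Product: 14 1,3-dioxoisoindolin-2-yl (1S,2S)-2-[1-(tert-butoxycarbonyl)-3-(2-methylbut-3-en-2-yl)-1H-indol-5-yl]-1,4-dimethylcyclohex-3-ene-1-carboxylate
Conditions: N-hydroxyphthalimide (1.1 equiv), DIC (1.2 equiv), DMAP (10 mol %), CH2Cl2, 25 °C
Reagents that add atoms: N-hydroxyphthalimide, O=C1c2ccccc2C(=O)N1O
Why: Steglich-type esterification, in which the activated acyl group of the tertiary acid is captured by N-hydroxyphthalimide to give the redox-active ester, as is routine for tertiary acids.

Step 9
Reactants: 14 1,3-dioxoisoindolin-2-yl (1S,2S)-2-[1-(tert-butoxycarbonyl)-3-(2-methylbut-3-en-2-yl)-1H-indol-5-yl]-1,4-dimethylcyclohex-3-ene-1-carboxylate; 10 tert-butyl 5-ethenyl-3-(2-methylbut-3-en-2-yl)-1H-indole-1-carboxylate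
Product: 16 tert-butyl 5-[(E)-2-{(1S,2R)-2-[1-(tert-butoxycarbonyl)-3-(2-methylbut-3-en-2-yl)-1H-indol-5-yl]-1,4-dimethylcyclohex-3-en-1-yl}ethenyl]-3-(2-methylbut-3-en-2-yl)-1H-indole-1-carboxylate, via tertiary cyclohexenyl radical 15 (not isolated)
Conditions: Pd(PPh3)2Cl2 (5 mol %), Xantphos (6 mol %), 10 (2.5 equiv), DMA, blue LEDs (450 nm), 25 °C
Reagents that add atoms: none
Why: Photoexcited Pd(0)–Xantphos transfers one electron to the N-acyloxyphthalimide of 14, which loses phthalimide anion and CO2 to give the planar tertiary C6 radical 15 and Pd(I); 15 adds to the terminal CH2 of the vinyl group of 10, the benzylic radical recombines with Pd(I), and syn β-hydride elimination releases the (E)-alkene while the phthalimide anion takes up the proton and returns Pd(0). The closest known reaction type is the irradiation-induced palladium-catalysed decarboxylative Heck reaction of tertiary alkyl N-(acyloxy)phthalimides with vinylarenes. No ring is closed; the step forms the C6–C7 bond that joins the two halves. The C6 stereocentre is erased in 15 and set anew under control of C1: A(1,2) strain between the in-plane C6 methyl group and the C1 substituent turns the indolyl group pseudoaxial in the half-chair, where it covers one lobe of the radical, so the vinylarene should bond to the opposite face and place the alkenyl group trans to the indolyl and the methyl cis, as in the target, whatever the C6 configuration of 14. The step needs chemoselectivity among several C=C bonds, which the nucleophilic tertiary radical should secure by adding much faster to the conjugated, unhindered styrene-type CH2 of 10 (used in excess) than to the unactivated 1,1-dimethylallyl vinyl groups, the trisubstituted ring alkene or the hindered product alkene; the E-geometry follows from the β-hydride elimination with the bulky tertiary group anti to the aryl ring.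

Step 10
Reactants: 16 tert-butyl 5-[(E)-2-{(1S,2R)-2-[1-(tert-butoxycarbonyl)-3-(2-methylbut-3-en-2-yl)-1H-indol-5-yl]-1,4-dimethylcyclohex-3-en-1-yl}ethenyl]-3-(2-methylbut-3-en-2-yl)-1H-indole-1-carboxylate
Product: 17 5-[(E)-2-{(1S,2R)-1,4-dimethyl-2-[3-(2-methylbut-3-en-2-yl)-1H-indol-5-yl]cyclohex-3-en-1-yl}ethenyl]-3-(2-methylbut-3-en-2-yl)-1H-indole (EANPDB:ANNO_00013)
Conditions: K2CO3 (cat.), MeOH/THF 2:1, 50 °C
Reagents that add atoms: none
Why: Base-mediated methanolysis of the two indole N-carbamates (acyl-azole-type carbamates cleaved by methoxide), under conditions that should leave the alkenes, the acid-sensitive 1,1-dimethylallyl groups and both stereocentres untouched.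

**Compound list**

1 | methyl 3,3-dimethylpent-4-enoate | C=CC(C)(C)CC(=O)OC | starting material
2 | 3,3-dimethylpent-4-enal | C=CC(C)(C)CC=O | intermediate
3 | 4-bromophenylhydrazine hydrochloride | Cl.NNc1ccc(Br)cc1 | starting material
4 | (E)-1-(4-bromophenyl)-2-(3,3-dimethylpent-4-en-1-ylidene)hydrazine | C=CC(C)(C)C/C=N/Nc1ccc(Br)cc1 | intermediate (not isolated)
5 | 5-bromo-3-(2-methylbut-3-en-2-yl)-1H-indole | C=CC(C)(C)c1c[nH]c2ccc(Br)cc12 | intermediate
6 | tert-butyl 5-bromo-3-(2-methylbut-3-en-2-yl)-1H-indole-1-carboxylate | C=CC(C)(C)c1cn(C(=O)OC(C)(C)C)c2ccc(Br)cc12 | intermediate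
7 | isoprene (2-methylbuta-1,3-diene) | C=CC(C)=C | starting material
8 | tert-butyl 5-[(1E)-3-methylbuta-1,3-dien-1-yl]-3-(2-methylbut-3-en-2-yl)-1H-indole-1-carboxylate | C=CC(C)(C)c1cn(C(=O)OC(C)(C)C)c2ccc(/C=C/C(C)=C)cc12 | intermediate
9 | 4,4,5,5-tetramethyl-2-vinyl-1,3,2-dioxaborolane | C=CB1OC(C)(C)C(C)(C)O1 | starting material
10 | tert-butyl 5-ethenyl-3-(2-methylbut-3-en-2-yl)-1H-indole-1-carboxylate | C=CC(C)(C)c1cn(C(=O)OC(C)(C)C)c2ccc(C=C)cc12 | intermediate
11 | methacrolein (2-methylprop-2-enal) | C=C(C)C=O | starting material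
12 | tert-butyl 5-[(1S,6S)-6-formyl-3,6-dimethylcyclohex-2-en-1-yl]-3-(2-methylbut-3-en-2-yl)-1H-indole-1-carboxylate (formyl cis to indolyl) | O=C[C@@]1(C)CCC(C)=C[C@H]1c1ccc2n(C(=O)OC(C)(C)C)cc(C(C)(C)C=C)c2c1 | intermediate
13 | (1S,2S)-2-[1-(tert-butoxycarbonyl)-3-(2-methylbut-3-en-2-yl)-1H-indol-5-yl]-1,4-dimethylcyclohex-3-ene-1-carboxylic acid | OC(=O)[C@@]1(C)CCC(C)=C[C@H]1c1ccc2n(C(=O)OC(C)(C)C)cc(C(C)(C)C=C)c2c1 | intermediate
14 | 1,3-dioxoisoindolin-2-yl (1S,2S)-2-[1-(tert-butoxycarbonyl)-3-(2-methylbut-3-en-2-yl)-1H-indol-5-yl]-1,4-dimethylcyclohex-3-ene-1-carboxylate | O=C(ON1C(=O)c2ccccc2C1=O)[C@@]1(C)CCC(C)=C[C@H]1c1ccc2n(C(=O)OC(C)(C)C)cc(C(C)(C)C=C)c2c1 | intermediate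
15 | 2-[1-(tert-butoxycarbonyl)-3-(2-methylbut-3-en-2-yl)-1H-indol-5-yl]-1,4-dimethylcyclohex-3-en-1-yl radical (aryl-bearing stereocentre as in 14, radical carbon planar) | C[C]1CCC(C)=C[C@H]1c1ccc2n(C(=O)OC(C)(C)C)cc(C(C)(C)C=C)c2c1 | intermediate (not isolated)
16 | tert-butyl 5-[(E)-2-{(1S,2R)-2-[1-(tert-butoxycarbonyl)-3-(2-methylbut-3-en-2-yl)-1H-indol-5-yl]-1,4-dimethylcyclohex-3-en-1-yl}ethenyl]-3-(2-methylbut-3-en-2-yl)-1H-indole-1-carboxylate (alkenyl trans to indolyl) | C=CC(C)(C)c1cn(C(=O)OC(C)(C)C)c2ccc(/C=C/[C@]3(C)CCC(C)=C[C@H]3c3ccc4n(C(=O)OC(C)(C)C)cc(C(C)(C)C=C)c4c3)cc12 | intermediate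
17 | 5-[(E)-2-{(1S,2R)-1,4-dimethyl-2-[3-(2-methylbut-3-en-2-yl)-1H-indol-5-yl]cyclohex-3-en-1-yl}ethenyl]-3-(2-methylbut-3-en-2-yl)-1H-indole | C=CC(C)(C)c1c[nH]c2ccc(/C=C/[C@]3(C)CCC(C)=C[C@H]3c3ccc4[nH]cc(C(C)(C)C=C)c4c3)cc12 | target

**Step count and risks**

Total steps: 10. Longest linear sequence: 9 steps (1 → 2 → 5 → 6 → 8 → 12 → 13 → 14 → 16 → 17); step 5 supplies 10 on a one-step branch from 6.

Steps most likely to fail:

1. Step 9. What may go wrong: insufficient facial discrimination at the planar C6 radical (bonding syn to the indolyl); capture of the tertiary radical by Pd(I) followed by β-hydride elimination toward C1 or C5; and, if trapping is slow, 1,2-vinyl shift of the homoallylic radical with ring contraction to a benzylic radical. The fallback sets out from 14 and comes back at 16; it is a palladium-free radical addition–fragmentation with a bulkier acceptor. Bromide 6 is first taken through a Heck reaction with phenyl vinyl sulfone (Pd(OAc)2, P(o-tol)3, Et3N, DMF, 100 °C) to tert-butyl 5-[(E)-2-(benzenesulfonyl)ethenyl]-3-(2-methylbut-3-en-2-yl)-1H-indole-1-carboxylate F1. Ester 14 and F1 are then irradiated with Ru(bpy)3(PF6)2 (1 mol %), Hantzsch ester and i-Pr2NEt in CH2Cl2 (blue LEDs, 25 °C). Radical 15 adds to the sulfonyl-bearing carbon of F1, a more hindered trajectory that should raise the anti preference, and the benzylic radical expels the sulfonyl radical to give 16 with the E-alkene; no alkylpalladium species can form.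

2. Step 6. What may go wrong: poor endo/exo and facial discrimination with an α-substituted enal and an acyclic aryl diene (the exo adduct carries the opposite C1), or acid-induced oligomerisation of the electron-rich diene and loss of a Boc group. The fallback sets out from 8 and comes back at 12; asymmetric induction is replaced by resolution. Diene 8 and methacrolein 11 are combined under Me2AlCl (CH2Cl2, −78 °C), which should give the formyl-endo adduct as the racemate, that is 12 together with its mirror image tert-butyl 5-[(1R,6R)-6-formyl-3,6-dimethylcyclohex-2-en-1-yl]-3-(2-methylbut-3-en-2-yl)-1H-indole-1-carboxylate F2. Preparative chromatography on a chiral stationary phase (SFC) separates the two, and the absolute configuration is assigned by crystallography of a derivative or by VCD before 12 is carried on.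

3. Step 4. What may go wrong: addition of the arylpalladium to the methyl-substituted end of isoprene (regioisomeric diene), amine capture of the π-allylpalladium intermediate, and thermal oligomerisation of the product diene. The fallback sets out from 6 and comes back at 8; it uses a Heck reaction on a terminal alkene without regiochemical ambiguity, followed by dehydration. Bromide 6 and 2-methylbut-3-en-2-ol (Pd(OAc)2, P(o-tol)3, Et3N, MeCN, 90 °C) should give tert-butyl 5-[(1E)-3-hydroxy-3-methylbut-1-en-1-yl]-3-(2-methylbut-3-en-2-yl)-1H-indole-1-carboxylate F3. Its tertiary allylic alcohol is dehydrated with the Burgess reagent (benzene, 50 °C), where only the methyl hydrogens can be lost, to give diene 8.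

Further compounds
F1 | step 9 | tert-butyl 5-[(E)-2-(benzenesulfonyl)ethenyl]-3-(2-methylbut-3-en-2-yl)-1H-indole-1-carboxylate | C=CC(C)(C)c1cn(C(=O)OC(C)(C)C)c2ccc(/C=C/S(=O)(=O)c3ccccc3)cc12
F2 | step 6 | tert-butyl 5-[(1R,6R)-6-formyl-3,6-dimethylcyclohex-2-en-1-yl]-3-(2-methylbut-3-en-2-yl)-1H-indole-1-carboxylate | O=C[C@]1(C)CCC(C)=C[C@@H]1c1ccc2n(C(=O)OC(C)(C)C)cc(C(C)(C)C=C)c2c1
F3 | step 4 | tert-butyl 5-[(1E)-3-hydroxy-3-methylbut-1-en-1-yl]-3-(2-methylbut-3-en-2-yl)-1H-indole-1-carboxylate | C=CC(C)(C)c1cn(C(=O)OC(C)(C)C)c2ccc(/C=C/C(C)(C)O)cc12
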